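One percentage point of the free monomer charged is 2.00 µM here, and the candidate step from protic impurity and free monomer to quenched substrate takes them one for one, so the flask's 0.00400 mM of protic impurity costs 2.00% of the charge. This is the quench share q, protic impurity charged over free monomer charged, a small correction to be reckoned apart from the large turnover into chains.

| setting | violet | green | red | flask |
|---|---|---|---|---|
| free monomer | 2.0 × 10⁻⁴ M | 2.0 × 10⁻⁴ M | 2.0 × 10⁻⁴ M | 2.0 × 10⁻⁴ M |
| transfer agent | 0.0060 mM | 0.0060 mM | 0.0030 mM | 0.00600 mM |
| protic impurity | 0.0056 mM | 0.0088 mM | 0.0040 mM | 0.00400 mM |
| pre-initiator | 20 µM | 20 µM | 20 µM | 20 µM |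
| remark | run made earlier | run made earlier | run made earlier |  |
| time |  |  |  | 2.0 min |

| run | time / s | monomer in chains / % | free monomer / % |
|---|---|---|---|
| violet | 30.0 | 6.0 | 88.9 |
| violet | 60.0 | 13.9 | 82.1 |
| violet | 90.0 | 21.6 | 75.5 |
| violet | 120 | 29.8 | 65.5 |
| green | 10.0 | 2.5 | 92.8 |
| green | 20.0 | 2.6 | 93.0 |
| green | 50.0 | 11.9 | 82.3 |
| green | 120 | 28.0 | 64.4 |
| red | 30.0 | 7.2 | 92.6 |
| red | 60.0 | 15.2 | 82.5 |
| red | 90.0 | 23.9 | 74.3 |
| red | 120 | 35.5 | 64.3 |

(readings scatter by 1 percentage point)

- the average divides the monomer in chains by the number of chains begun, living and dead together
- candidate steps: free monomer + initiator -> living end + monomer in chains; free monomer + living end -> monomer in chains + living end; living end + transfer agent -> dead chain; protic impurity + free monomer -> quenched substrate; pre-initiator -> initiator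
- the earlier runs do not show the number of chains; that part of a forecast is a guess

- average number of monomer units in a chain (chains begun, living or dead) at 2.0 min
- part of the free monomer that has reacted at 2.0 min

The settings can be turned one at a time. More protic impurity should by hand remove q early and leave the rest to run as before, and the green run at 10.0 s already lacks 4.70% between its two readings, against its q of 4.40%. The survivor fraction s, free monomer divided by the charge that the quench leaves, reads 67.4% in the violet run and 67.4% in the green run at 120 s. Less transfer agent should keep more living ends, and the red run's s of 65.6% is lower, though by about the scatter; the flask's 0.00600 mM matches violet and green, and its 120 s matches their last reading, so s carries over unchanged. Pre-initiator stands at 20 µM in the flask as in the violet, green and red runs, so these readings hold no change of it to compare, but by the candidate steps one pre-initiator can begin one chain.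

My reckoning for the flask leaves 66.0% free, so c is 34.0%, of which 32.0% lies in chains, and with the whole pre-initiator charge as chains begun, dp comes to 3.20, a figure that fewer chains begun would raise.

The forecast gives dp 3.2 and c 33.5%, adding “If initiation is incomplete, dp would be higher”.

The flask gives dp 3.78 and c 33.4%.

    free monomer + initiator → living end + monomer in chains (k = 4800 M⁻¹ s⁻¹)
    free monomer + living end → monomer in chains + living end, rate k2*[living end]*[free monomer] (k = 290 M⁻¹ s⁻¹)
    living end + transfer agent → dead chain (kL = 1400 M⁻¹ s⁻¹)
    protic impurity + free monomer → quenched substrate (k = 3600 M⁻¹ s⁻¹)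
    pre-initiator → initiator (k = 0.0150 s⁻¹)

In the flask the half-life of pre-initiator by its own turning, 0.77 min, is far longer than that of initiator by its step with free monomer at 2.00 min, 1.1 s, and with 16.5% of the pre-initiator left and 0.0789 µM standing as initiator, living ends and dead chains together come to 16.6 µM, less than the 20 µM charged. The same flask read at 30 s holds 0% of its protic impurity and 2.00% as quenched substrate, so its c of 8.27% less q leaves 6.27%, the 6.27% in chains, q being 24.2% of c there.

(The readings are calculated on assumed constants, noise included.)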